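The oxolane is disconnected at the bond between the ring carbon that carries the aroyl group (C4) and the ring carbon that carries CH2OH (C3). Because C3 lies β and C4 lies α to the aryl ketone, this bond can be made as the C=C of an enone by intramolecular alkyne–ketone metathesis. An aryl alkyne, tethered through the ring oxygen to an α-alkoxy ketone, closes the 2,5-dihydrofuran ring and is itself turned into the aroyl group in one operation. The precursor is an enantiopure propargyl ether of an α-hydroxy ketone from Sharpless epoxide chemistry. Conjugate hydride addition anti to the C2 aryl group and equilibration then set the 2,3-cis-3,4-trans pattern.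

Key step: step 7

Remark: the oxolane atoms are numbered O1, C2 (aryl), C3 (CH2OH), C4 (aroyl), C5 throughout, also in the intermediates.

Step 1
Reactants: 1 methyl (2E)-3-(3,4,5-trimethoxyphenyl)prop-2-enoate
Product: 2 (2E)-3-(3,4,5-trimethoxyphenyl)prop-2-en-1-ol
Conditions: DIBAL-H (2.2 equiv), CH2Cl2, −78 → 0 °C; Rochelle salt work-up
Reagents that add atoms: none
Why: DIBAL-H reduces the conjugated ester at the carbonyl group only (1,2-reduction of an enoate to the allylic alcohol), leaving the E alkene untouched.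

Step 2
Reactants: 2 (2E)-3-(3,4,5-trimethoxyphenyl)prop-2-en-1-ol
Product: 3 [(2S,3S)-3-(3,4,5-trimethoxyphenyl)oxiran-2-yl]methanol
Conditions: Ti(OiPr)4 (10 mol %), L-(+)-diethyl tartrate (12 mol %), t-BuOOH, 4 Å MS, CH2Cl2, −20 °C
Reagents that add atoms: tert-butyl hydroperoxide, CC(C)(C)OO
Why: Sharpless asymmetric epoxidation of the E allylic alcohol; with L-(+)-diethyl tartrate the reagent should deliver oxygen to the alkene face that gives the (2S,3S)-epoxide, which fixes the absolute configuration of the future C2.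

Step 3
Reactants: 4 5-iodo-1,2,3-trimethoxybenzene; 5 prop-2-yn-1-ol
Product: 6 3-(3,4,5-trimethoxyphenyl)prop-2-yn-1-ol
Conditions: PdCl2(PPh3)2 (2 mol %), CuI (4 mol %), Et3N, THF, 23 °C
Reagents that add atoms: none
Why: Sonogashira coupling of an aryl iodide with a terminal alkyne tolerates the free propargylic hydroxyl group.

Step 4
Reactants: 3 [(2S,3S)-3-(3,4,5-trimethoxyphenyl)oxiran-2-yl]methanol; 6 3-(3,4,5-trimethoxyphenyl)prop-2-yn-1-ol
Product: 7 (2S,3R)-3-(3,4,5-trimethoxyphenyl)-3-{[3-(3,4,5-trimethoxyphenyl)prop-2-yn-1-yl]oxy}propane-1,2-diol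
Conditions: Ti(OiPr)4 (1.5 equiv), 6 (3 equiv), CH2Cl2, 23 → 40 °C; aq. tartaric acid work-up
Reagents that add atoms: none
Why: Titanium-assisted C3-selective ring opening of a 2,3-epoxy alcohol, in which the chelated titanium alkoxide activates the benzylic C–O bond and the alcohol attacks it in an SN2 manner with inversion, should set the benzylic ether carbon that becomes C2 of the oxolane.

Step 5
Reactants: 7 (2S,3R)-3-(3,4,5-trimethoxyphenyl)-3-{[3-(3,4,5-trimethoxyphenyl)prop-2-yn-1-yl]oxy}propane-1,2-diol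
Product: 8 (2S,3R)-1-[(tert-butyldiphenylsilyl)oxy]-3-(3,4,5-trimethoxyphenyl)-3-{[3-(3,4,5-trimethoxyphenyl)prop-2-yn-1-yl]oxy}propan-2-ol
Conditions: TBDPSCl (1.05 equiv), imidazole, CH2Cl2, 0 °C
Reagents that add atoms: tert-butyl(chloro)diphenylsilane, CC(C)(C)[Si](Cl)(c1ccccc1)c1ccccc1
Why: Silyl ether protection with the bulky chlorosilane should be selective for the primary over the hindered secondary hydroxyl group.

Step 6
Reactants: 8 (2S,3R)-1-[(tert-butyldiphenylsilyl)oxy]-3-(3,4,5-trimethoxyphenyl)-3-{[3-(3,4,5-trimethoxyphenyl)prop-2-yn-1-yl]oxy}propan-2-ol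
Product: 9 (3R)-1-[(tert-butyldiphenylsilyl)oxy]-3-(3,4,5-trimethoxyphenyl)-3-{[3-(3,4,5-trimethoxyphenyl)prop-2-yn-1-yl]oxy}propan-2-one
Conditions: Dess–Martin periodinane (1.3 equiv), CH2Cl2, 0 → 23 °C; the ketone is used without delay
Reagents that add atoms: none
Why: Dess–Martin oxidation of the secondary alcohol proceeds under neutral, non-enolising conditions, so the α-aryl-α-alkoxy stereocentre of the ketone should survive.

Step 7
Reactants: 9 (3R)-1-[(tert-butyldiphenylsilyl)oxy]-3-(3,4,5-trimethoxyphenyl)-3-{[3-(3,4,5-trimethoxyphenyl)prop-2-yn-1-yl]oxy}propan-2-one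
Product: 11 [(5R)-4-{[(tert-butyldiphenylsilyl)oxy]methyl}-5-(3,4,5-trimethoxyphenyl)-2,5-dihydrofuran-3-yl](3,4,5-trimethoxyphenyl)methanone, via fused oxetene 10 (not isolated)
Conditions: AgSbF6 (10 mol %), ClCH2CH2Cl, 23 → 60 °C
Reagents that add atoms: none
Why: The silver cation activates the ketone, the alkyne carbon remote from the aryl ring attacks the carbonyl carbon (forming C3–C4), and the aryl-stabilised vinyl cation is captured by the carbonyl oxygen to give fused oxetene 10, whose 4π-electrocyclic ring opening (retro-[2+2]) delivers the tetrasubstituted enone and moves the oxygen onto the former alkyne carbon, which thereby becomes the aroyl carbonyl. The closest known reaction type is the Lewis-acid-catalysed intramolecular alkyne–carbonyl metathesis of aryl alkynes with tethered aldehydes and ketones, which gives 1-aroylcyclopentenes and 3-acyl-2,5-dihydrofurans. The dihydrofuran ring closes in a 5-exo mode (the C=O bond and the second alkyne carbon both stay outside the new five-membered ring, which is preferred over the six-membered alternative), and the transient oxetene ring closes by O–C bond formation at the vinyl cation. No new stereocentre is created, since C3 and C4 become sp2, and the benzylic centre C2 set in step 4 is carried through. The step needs regioselectivity, secured by the 3,4,5-trimethoxyphenyl group, which stabilises positive charge only on the alkyne carbon bound to it, and it needs the α-aryl-α-alkoxy ketone not to enolise, which the aprotic, base-free medium and the low catalyst loading are meant to secure.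

Step 8
Reactants: 11 [(5R)-4-{[(tert-butyldiphenylsilyl)oxy]methyl}-5-(3,4,5-trimethoxyphenyl)-2,5-dihydrofuran-3-yl](3,4,5-trimethoxyphenyl)methanone
Product: 13 [(3R,4S,5S)-4-{[(tert-butyldiphenylsilyl)oxy]methyl}-5-(3,4,5-trimethoxyphenyl)oxolan-3-yl](3,4,5-trimethoxyphenyl)methanone, via silyl enol ether 12 (not isolated)
Conditions: Cu(OAc)2·H2O (5 mol %), 1,2-bis(diphenylphosphino)benzene (5 mol %), (EtO)2MeSiH (2 equiv), toluene, 0 → 23 °C; then K2CO3 (0.2 equiv), MeOH, 23 °C
Reagents that add atoms: none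
Why: Copper hydride conjugate reduction (1,4-hydrosilylation) should deliver hydride to the enone β-carbon C3 from the ring face opposite the neighbouring C2 aryl group, which puts the CH2OSi group cis to the aryl group, and base-catalysed methanolysis of silyl enol ether 12 under equilibrating conditions should leave the aroyl group at C4 trans to the C3 substituent (thermodynamic control at the ketone α-carbon).

Step 9
Reactants: 13 [(3R,4S,5S)-4-{[(tert-butyldiphenylsilyl)oxy]methyl}-5-(3,4,5-trimethoxyphenyl)oxolan-3-yl](3,4,5-trimethoxyphenyl)methanone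
Product: 14 [(3R,4S,5S)-4-(hydroxymethyl)-5-(3,4,5-trimethoxyphenyl)oxolan-3-yl](3,4,5-trimethoxyphenyl)methanone
Conditions: HF·pyridine, pyridine, THF, 0 → 23 °C
Reagents that add atoms: none
Why: Fluoride-mediated desilylation under buffered, non-basic conditions should free the primary alcohol without epimerising C4, the trans arrangement of CH2OH and aroyl group disfavouring hemiketal formation.

Compound list
1 | methyl (2E)-3-(3,4,5-trimethoxyphenyl)prop-2-enoate | COC(=O)/C=C/c1cc(OC)c(OC)c(OC)c1 | starting material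
2 | (2E)-3-(3,4,5-trimethoxyphenyl)prop-2-en-1-ol | OC/C=C/c1cc(OC)c(OC)c(OC)c1 | intermediate
3 | [(2S,3S)-3-(3,4,5-trimethoxyphenyl)oxiran-2-yl]methanol | OC[C@@H]1O[C@H]1c1cc(OC)c(OC)c(OC)c1 | intermediate
4 | 5-iodo-1,2,3-trimethoxybenzene | COc1cc(I)cc(OC)c1OC | starting material
5 | prop-2-yn-1-ol | C#CCO | starting material
6 | 3-(3,4,5-trimethoxyphenyl)prop-2-yn-1-ol | OCC#Cc1cc(OC)c(OC)c(OC)c1 | intermediate
7 | (2S,3R)-3-(3,4,5-trimethoxyphenyl)-3-{[3-(3,4,5-trimethoxyphenyl)prop-2-yn-1-yl]oxy}propane-1,2-diol | OC[C@H](O)[C@H](OCC#Cc1cc(OC)c(OC)c(OC)c1)c1cc(OC)c(OC)c(OC)c1 | intermediate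
8 | (2S,3R)-1-[(tert-butyldiphenylsilyl)oxy]-3-(3,4,5-trimethoxyphenyl)-3-{[3-(3,4,5-trimethoxyphenyl)prop-2-yn-1-yl]oxy}propan-2-ol | CC(C)(C)[Si](c1ccccc1)(c1ccccc1)OC[C@H](O)[C@H](OCC#Cc1cc(OC)c(OC)c(OC)c1)c1cc(OC)c(OC)c(OC)c1 | intermediate
9 | (3R)-1-[(tert-butyldiphenylsilyl)oxy]-3-(3,4,5-trimethoxyphenyl)-3-{[3-(3,4,5-trimethoxyphenyl)prop-2-yn-1-yl]oxy}propan-2-one | CC(C)(C)[Si](c1ccccc1)(c1ccccc1)OCC(=O)[C@H](OCC#Cc1cc(OC)c(OC)c(OC)c1)c1cc(OC)c(OC)c(OC)c1 | intermediate
10 | tert-butyl{[(4R)-4,7-bis(3,4,5-trimethoxyphenyl)-3,6-dioxabicyclo[3.2.0]hept-1(7)-en-5-yl]methoxy}diphenylsilane (fused oxetene; configuration at C5 not defined, lost on ring opening) | CC(C)(C)[Si](c1ccccc1)(c1ccccc1)OCC23OC(c4cc(OC)c(OC)c(OC)c4)=C2CO[C@@H]3c5cc(OC)c(OC)c(OC)c5 | intermediate (not isolated)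
11 | [(5R)-4-{[(tert-butyldiphenylsilyl)oxy]methyl}-5-(3,4,5-trimethoxyphenyl)-2,5-dihydrofuran-3-yl](3,4,5-trimethoxyphenyl)methanone | CC(C)(C)[Si](c1ccccc1)(c1ccccc1)OCC2=C(C(=O)c3cc(OC)c(OC)c(OC)c3)CO[C@@H]2c4cc(OC)c(OC)c(OC)c4 | intermediate
12 | {[(4S,5S)-4-{[(tert-butyldiphenylsilyl)oxy]methyl}-5-(3,4,5-trimethoxyphenyl)oxolan-3-ylidene](3,4,5-trimethoxyphenyl)methoxy}(diethoxy)methylsilane (enol ether geometry not defined) | CCO[Si](C)(OCC)OC(c1cc(OC)c(OC)c(OC)c1)=C2CO[C@H](c3cc(OC)c(OC)c(OC)c3)[C@@H]2CO[Si](c4ccccc4)(c5ccccc5)C(C)(C)C | intermediate (not isolated)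
13 | [(3R,4S,5S)-4-{[(tert-butyldiphenylsilyl)oxy]methyl}-5-(3,4,5-trimethoxyphenyl)oxolan-3-yl](3,4,5-trimethoxyphenyl)methanone | COc1cc(C(=O)[C@H]2CO[C@H](c3cc(OC)c(OC)c(OC)c3)[C@@H]2CO[Si](c4ccccc4)(c5ccccc5)C(C)(C)C)cc(OC)c1OC | intermediate
14 | [(3R,4S,5S)-4-(hydroxymethyl)-5-(3,4,5-trimethoxyphenyl)oxolan-3-yl](3,4,5-trimethoxyphenyl)methanone | COc1cc(C(=O)[C@H]2CO[C@H](c3cc(OC)c(OC)c(OC)c3)[C@@H]2CO)cc(OC)c1OC | target

Total step count: 9. Longest linear sequence: 8 steps (steps 1, 2, 4, 5, 6, 7, 8, 9); step 3 is a one-step branch.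

Steps most likely to fail

Step 7. The Lewis acid may enolise the α-aryl-α-alkoxy ketone, with erosion of enantiopurity. The alkyne may add only sluggishly to the doubly α-oxygenated carbonyl group, or the electron-rich arene may add to the activated alkyne instead. The fallback sets out from 9 and comes back at 11; it forms the same C3–C4 ring bond with a ruthenium carbene and never exposes a ketone to acid. Non-basic methylenation of 9 (Cp2TiMe2, toluene, 65 °C) should give the 1,6-enyne tert-butyl{[(3R)-2-methylidene-3-(3,4,5-trimethoxyphenyl)-3-{[3-(3,4,5-trimethoxyphenyl)prop-2-yn-1-yl]oxy}propyl]oxy}diphenylsilane F1. Ring-closing enyne metathesis (second-generation Grubbs catalyst RuCl2(=CHPh)(PCy3)(H2IMes), ethylene, toluene, 80 °C) should then give the diene tert-butyl{[(2R)-2-(3,4,5-trimethoxyphenyl)-4-[1-(3,4,5-trimethoxyphenyl)ethenyl]-2,5-dihydrofuran-3-yl]methoxy}diphenylsilane F2. Dihydroxylation of its less hindered 1,1-disubstituted alkene (OsO4 cat., NMO, acetone/water) should give 1-[(5R)-4-{[(tert-butyldiphenylsilyl)oxy]methyl}-5-(3,4,5-trimethoxyphenyl)-2,5-dihydrofuran-3-yl]-1-(3,4,5-trimethoxyphenyl)ethane-1,2-diol F3, and NaIO4 cleavage of this diol gives 11.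

Step 8. Hydride delivery to the tetrasubstituted, flanked enone may be slow, may go to the carbonyl group instead, or may lack facial selectivity. The fallback sets out from 11 and comes back at 13. Homogeneous hydrogenation ([Ir(cod)(PCy3)(py)]PF6, H2, CH2Cl2) should add both hydrogens syn from the face opposite the C2 aryl group and give the all-cis ketone [(3S,4S,5S)-4-{[(tert-butyldiphenylsilyl)oxy]methyl}-5-(3,4,5-trimethoxyphenyl)oxolan-3-yl](3,4,5-trimethoxyphenyl)methanone F4. Epimerisation of the ketone α-carbon with DBU in CH2Cl2 then leads to the more stable 3,4-trans isomer 13.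

Step 4. The opening at the electron-rich benzylic carbon may take on carbocation character, with partial loss of configuration, and isopropoxide from the titanium reagent may compete with alcohol 6. The fallback sets out from 2 and 6 and comes back at 9 through steps 5 and 6; it sets the benzylic ether centre by catalyst control instead of by substitution at a preformed stereocentre. Acylation of 2 (ClCO2Me, pyridine, CH2Cl2) gives methyl (2E)-3-(3,4,5-trimethoxyphenyl)prop-2-en-1-yl carbonate F5. Iridium-catalysed asymmetric allylic etherification ([Ir(cod)Cl]2, the enantiomer of the BINOL-derived bis(1-phenylethyl)amine phosphoramidite ligand that delivers the (S)-ether, the copper alkoxide made from 6, n-BuLi and CuI, THF) should give the branched ether 5-[(1S)-1-{[3-(3,4,5-trimethoxyphenyl)prop-2-yn-1-yl]oxy}prop-2-en-1-yl]-1,2,3-trimethoxybenzene F6. Dihydroxylation of the vinyl group (OsO4 cat., NMO) gives 7 together with its epimer (2R,3R)-3-(3,4,5-trimethoxyphenyl)-3-{[3-(3,4,5-trimethoxyphenyl)prop-2-yn-1-yl]oxy}propane-1,2-diol F7. Both are silylated as in step 5, the epimer giving (2R,3R)-1-[(tert-butyldiphenylsilyl)oxy]-3-(3,4,5-trimethoxyphenyl)-3-{[3-(3,4,5-trimethoxyphenyl)prop-2-yn-1-yl]oxy}propan-2-ol F8, and both converge on ketone 9 in the oxidation of step 6.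

Further compounds
F1 | step 7 | tert-butyl{[(3R)-2-methylidene-3-(3,4,5-trimethoxyphenyl)-3-{[3-(3,4,5-trimethoxyphenyl)prop-2-yn-1-yl]oxy}propyl]oxy}diphenylsilane | CC(C)(C)[Si](c1ccccc1)(c1ccccc1)OCC(=C)[C@H](OCC#Cc1cc(OC)c(OC)c(OC)c1)c1cc(OC)c(OC)c(OC)c1
F2 | step 7 | tert-butyl{[(2R)-2-(3,4,5-trimethoxyphenyl)-4-[1-(3,4,5-trimethoxyphenyl)ethenyl]-2,5-dihydrofuran-3-yl]methoxy}diphenylsilane | CC(C)(C)[Si](c1ccccc1)(c1ccccc1)OCC2=C(C(=C)c3cc(OC)c(OC)c(OC)c3)CO[C@@H]2c4cc(OC)c(OC)c(OC)c4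
F3 | step 7 | 1-[(5R)-4-{[(tert-butyldiphenylsilyl)oxy]methyl}-5-(3,4,5-trimethoxyphenyl)-2,5-dihydrofuran-3-yl]-1-(3,4,5-trimethoxyphenyl)ethane-1,2-diol (both epimers at the carbinol carbon) | CC(C)(C)[Si](c1ccccc1)(c1ccccc1)OCC2=C(C(O)(CO)c3cc(OC)c(OC)c(OC)c3)CO[C@@H]2c4cc(OC)c(OC)c(OC)c4
F4 | step 8 | [(3S,4S,5S)-4-{[(tert-butyldiphenylsilyl)oxy]methyl}-5-(3,4,5-trimethoxyphenyl)oxolan-3-yl](3,4,5-trimethoxyphenyl)methanone | COc1cc(C(=O)[C@@H]2CO[C@H](c3cc(OC)c(OC)c(OC)c3)[C@@H]2CO[Si](c4ccccc4)(c5ccccc5)C(C)(C)C)cc(OC)c1OC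
F5 | step 4 | methyl (2E)-3-(3,4,5-trimethoxyphenyl)prop-2-en-1-yl carbonate | COC(=O)OC/C=C/c1cc(OC)c(OC)c(OC)c1
F6 | step 4 | 5-[(1S)-1-{[3-(3,4,5-trimethoxyphenyl)prop-2-yn-1-yl]oxy}prop-2-en-1-yl]-1,2,3-trimethoxybenzene | C=C[C@H](OCC#Cc1cc(OC)c(OC)c(OC)c1)c1cc(OC)c(OC)c(OC)c1
F7 | step 4 | (2R,3R)-3-(3,4,5-trimethoxyphenyl)-3-{[3-(3,4,5-trimethoxyphenyl)prop-2-yn-1-yl]oxy}propane-1,2-diol | OC[C@@H](O)[C@H](OCC#Cc1cc(OC)c(OC)c(OC)c1)c1cc(OC)c(OC)c(OC)c1
F8 | step 4 | (2R,3R)-1-[(tert-butyldiphenylsilyl)oxy]-3-(3,4,5-trimethoxyphenyl)-3-{[3-(3,4,5-trimethoxyphenyl)prop-2-yn-1-yl]oxy}propan-2-ol | CC(C)(C)[Si](c1ccccc1)(c1ccccc1)OC[C@@H](O)[C@H](OCC#Cc1cc(OC)c(OC)c(OC)c1)c1cc(OC)c(OC)c(OC)c1
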